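**Retrosynthetic overview**
1. Target 20 ⇐ global LiAlH4 reduction of triester 19 (two methyl esters and the aryl pivalate); the C3 side chain ⇐ Negishi coupling of aryl bromide 16 with a zinc homoenolate.
2. trans-Dihydrobenzofuran ester 16 ⇐ hypervalent-iodine ring contraction (1,2-aryl shift) of (2S)-flavanone 14; C2 is carried through and C3 is set trans to it.
3. (2S)-Flavanone 14 ⇐ catalytic asymmetric condensation/oxa-Michael annulation of acetophenone 6 with aldehyde 12 (new step, sets C2).
4. 6 ⇐ catechol (O-methylation, bromination, ortho-acetylation); 12 ⇐ p-cresol (bromination/hydrolysis, Cu-methoxylation, pivaloylation).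
5. Ring order: both benzene rings are bought; the pyranone ring is closed first, then contracted to the dihydrofuran ring.

Assumption: the sense of induction in step 6 has to be found by experiment; the cinchona pseudoenantiomer that gives the (2S)-flavanone (CD check) is the one meant, and each one-pot operation is counted as one step.

**Route**

Step 1
Reactants: 1 catechol
Product: 2 guaiacol (2-methoxyphenol)
Conditions: MeI (1.0 equiv), Li2CO3, DMF, 55 °C (1 in 1.3-fold excess; 2 distilled)
Reagents that add atoms: iodomethane CI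
Why: Williamson mono-O-methylation; the weak base ionises only one OH of the more acidic catechol and the excess of 1 suppresses veratrole.

Step 2
Reactants: 2 guaiacol
Product: 3 4-bromo-2-methoxyphenol
Conditions: NBS (1.0 equiv), MeCN, 0 °C → rt
Reagents that add atoms: N-bromosuccinimide O=C1CCC(=O)N1Br
Why: Electrophilic aromatic bromination; OH is the stronger director, so bromine enters para to it.

Step 3
Reactants: 3 4-bromo-2-methoxyphenol; 4 acetyl chloride
Product: 6 1-(5-bromo-2-hydroxy-3-methoxyphenyl)ethan-1-one, via 4-bromo-2-methoxyphenyl acetate 5 (not isolated)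
Conditions: AcCl (1.5 equiv), TiCl4 (1.5 equiv), neat, 120 °C, 1 h; aq. HCl work-up
Reagents that add atoms: none
Why: One-pot O-acetylation and TiCl4-mediated Fries rearrangement (titanium-phenoxide-directed ortho-acylation); the para position is blocked by Br, so the acetyl group goes to the only free ortho carbon, and TiCl4 rather than AlCl3 limits O-demethylation.

Step 4
Reactants: 7 p-cresol
Product: 10 3,5-dibromo-4-hydroxybenzaldehyde, via 2,6-dibromo-4-methylphenol 8 (not isolated), via 2,6-dibromo-4-(dibromomethyl)phenol 9 (not isolated)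
Conditions: Br2 (2.05 equiv), 1,2-dichlorobenzene, 35 °C; Br2 (2.1 equiv), 150 °C; then H2O, 100 °C
Reagents that add atoms: bromine BrBr; water O
Why: Ortho,ortho-dibromination (SEAr), then thermal benzylic dibromination and hydrolysis of the benzal bromide, the established technical one-pot route to this aldehyde.

Step 5
Reactants: 10 3,5-dibromo-4-hydroxybenzaldehyde
Product: 12 4-formyl-2,6-dimethoxyphenyl pivalate, via sodium 4-formyl-2,6-dimethoxyphenolate 11 (not isolated)
Conditions: NaOMe (3.3 equiv, 30% in MeOH), CuCl (5 mol %), DMF, 115 °C; MeOH distilled off; then PivCl (1.5 equiv), 0 °C → rt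
Reagents that add atoms: sodium methoxide [Na+].[O-]C; pivaloyl chloride CC(C)(C)C(Cl)=O
Why: Cu(I)-catalysed Ullmann-type methoxylation of both C–Br bonds, then O-acylation of the sodium phenolate in the same pot, by analogy with the technical one-pot methoxylation/O-methylation to 3,4,5-trimethoxybenzaldehyde; the hindered pivalate masks the oxidation-prone phenol and is removed by hydride at the end.

Step 6
Reactants: 6 1-(5-bromo-2-hydroxy-3-methoxyphenyl)ethan-1-one; 12 4-formyl-2,6-dimethoxyphenyl pivalate
Product: 14 4-[(2S)-6-bromo-8-methoxy-4-oxo-3,4-dihydro-2H-chromen-2-yl]-2,6-dimethoxyphenyl pivalate, via 2'-hydroxychalcone 13 (not isolated)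
Conditions: 9-amino-9-deoxy-epi-hydroquinidine or 9-amino-9-deoxy-epi-hydroquinine (20 mol %, the pseudoenantiomer that gives the (2S) product), TFA (40 mol %), 4 Å MS, toluene, 45 °C, 48 h; recrystallise (EtOH) to ≥99% ee
Reagents that add atoms: none
Why: Proposed new method: an enantioselective primary-amine-salt-catalysed Kabbe-type annulation. The cinchona 9-amine condenses with the o-hydroxyaryl ketone (ketimine/enamine stabilised by the OH···N bond), Mannich/aldol addition to the aldehyde and loss of water give chalcone 13 as its N–H iminium, and the phenoxide–iminium zwitterion closes 6-endo (oxa-Michael) on the Cβ face left open by the quinoline and quinuclidinium units, which sets C2 as S. The water released hydrolyses the product enamine and turns the catalyst over. Closest known reactions: the racemic pyrrolidine-mediated Kabbe condensation to chromanones/flavanones, and cinchona-primary-amine iminium-catalysed oxa-Michael additions of oximes and hydroperoxides to enones.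

Step 7
Reactants: 14 (2S)-flavanone
Product: 16 methyl (2S,3S)-5-bromo-2-[3,5-dimethoxy-4-(pivaloyloxy)phenyl]-7-methoxy-2,3-dihydro-1-benzofuran-3-carboxylate, via 4-methoxy-2H-chromene enol ether 15 (not isolated)
Conditions: PhI(OAc)2 (1.2 equiv), conc. H2SO4 (cat.), HC(OMe)3, rt, 2 h; aq. NaHCO3 work-up
Reagents that add atoms: trimethyl orthoformate COC(OC)OC; water O
Why: Hypervalent-iodine oxidative ring contraction of a flavanone (1,2-aryl shift). Enol ether 15 is attacked by I(III) at C3 anti to the 2-aryl group, the ketalised C4 lets ring carbon C4a migrate to C3 with inversion and loss of PhI, and the resulting orthoester cation collapses to the methyl ester. C2 is untouched and C3 is set trans to it, so (2S) gives (2S,3S).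

Step 8
Reactants: 16 bromo ester; 17 methyl 3-bromopropanoate
Product: 19 methyl (2S,3S)-2-[3,5-dimethoxy-4-(pivaloyloxy)phenyl]-7-methoxy-5-(3-methoxy-3-oxopropyl)-2,3-dihydro-1-benzofuran-3-carboxylate, via (3-methoxy-3-oxopropyl)zinc bromide 18 (not isolated)
Conditions: 17 (2 equiv), Zn dust, LiCl, THF, 40 °C; then 16, Pd(OAc)2 (2 mol %), SPhos (4 mol %), THF, 25–45 °C
Reagents that add atoms: none
Why: Negishi sp3–sp2 cross-coupling of a zinc homoenolate with the unhindered aryl bromide; the esters, the aryl pivalate and both stereocentres are inert to RZnBr and Pd/SPhos under these neutral conditions.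

Step 9
Reactants: 19 triester
Product: 20 4-[(2S,3R)-3-(hydroxymethyl)-5-(3-hydroxypropyl)-7-methoxy-2,3-dihydro-1-benzofuran-2-yl]-2,6-dimethoxyphenol (target)
Conditions: LiAlH4 (4 equiv), THF, 0 °C → rt; Rochelle-salt work-up
Reagents that add atoms: none
Why: Global hydride reduction turns both methyl esters into primary alcohols and cleaves the aryl pivalate to the free phenol; no bond at C2 or C3 is touched, and the C3 descriptor changes from S to R only because CH2OH ranks below C2.

**Compound list**
1 | catechol (benzene-1,2-diol) | Oc1ccccc1O | starting material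
2 | guaiacol (2-methoxyphenol) | COc1ccccc1O | intermediate
3 | 4-bromo-2-methoxyphenol | COc1cc(Br)ccc1O | intermediate
4 | acetyl chloride | CC(Cl)=O | starting material
5 | 4-bromo-2-methoxyphenyl acetate | COc1cc(Br)ccc1OC(C)=O | intermediate (not isolated)
6 | 1-(5-bromo-2-hydroxy-3-methoxyphenyl)ethan-1-one | COc1cc(Br)cc(C(C)=O)c1O | intermediate
7 | p-cresol (4-methylphenol) | Cc1ccc(O)cc1 | starting material
8 | 2,6-dibromo-4-methylphenol | Cc1cc(Br)c(O)c(Br)c1 | intermediate (not isolated)
9 | 2,6-dibromo-4-(dibromomethyl)phenol | BrC(Br)c1cc(Br)c(O)c(Br)c1 | intermediate (not isolated)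
10 | 3,5-dibromo-4-hydroxybenzaldehyde | O=Cc1cc(Br)c(O)c(Br)c1 | intermediate
11 | sodium 4-formyl-2,6-dimethoxyphenolate | COc1cc(C=O)cc(OC)c1[O-].[Na+] | intermediate (not isolated)
12 | 4-formyl-2,6-dimethoxyphenyl pivalate | COc1cc(C=O)cc(OC)c1OC(=O)C(C)(C)C | intermediate
13 | 4-[(1E)-3-(5-bromo-2-hydroxy-3-methoxyphenyl)-3-oxoprop-1-en-1-yl]-2,6-dimethoxyphenyl pivalate (2'-hydroxychalcone) | COc1cc(/C=C/C(=O)c2cc(Br)cc(OC)c2O)cc(OC)c1OC(=O)C(C)(C)C | intermediate (not isolated)
14 | 4-[(2S)-6-bromo-8-methoxy-4-oxo-3,4-dihydro-2H-chromen-2-yl]-2,6-dimethoxyphenyl pivalate ((S)-flavanone) | COc1cc([C@@H]2CC(=O)c3cc(Br)cc(OC)c3O2)cc(OC)c1OC(=O)C(C)(C)C | intermediate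
15 | 4-[(2S)-6-bromo-4,8-dimethoxy-2H-chromen-2-yl]-2,6-dimethoxyphenyl pivalate (enol ether) | COc1cc([C@@H]2C=C(OC)c3cc(Br)cc(OC)c3O2)cc(OC)c1OC(=O)C(C)(C)C | intermediate (not isolated)
16 | methyl (2S,3S)-5-bromo-2-[3,5-dimethoxy-4-(pivaloyloxy)phenyl]-7-methoxy-2,3-dihydro-1-benzofuran-3-carboxylate (trans) | COc1cc([C@H]2Oc3c(OC)cc(Br)cc3[C@@H]2C(=O)OC)cc(OC)c1OC(=O)C(C)(C)C | intermediate
17 | methyl 3-bromopropanoate | COC(=O)CCBr | starting material
18 | (3-methoxy-3-oxopropyl)zinc bromide | COC(=O)CC[Zn]Br | intermediate (not isolated)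
19 | methyl (2S,3S)-2-[3,5-dimethoxy-4-(pivaloyloxy)phenyl]-7-methoxy-5-(3-methoxy-3-oxopropyl)-2,3-dihydro-1-benzofuran-3-carboxylate | COc1cc([C@H]2Oc3c(OC)cc(CCC(=O)OC)cc3[C@@H]2C(=O)OC)cc(OC)c1OC(=O)C(C)(C)C | intermediate
20 | 4-[(2S,3R)-3-(hydroxymethyl)-5-(3-hydroxypropyl)-7-methoxy-2,3-dihydro-1-benzofuran-2-yl]-2,6-dimethoxyphenol | COc1cc([C@H]2Oc3c(OC)cc(CCCO)cc3[C@@H]2CO)cc(OC)c1O | target

**Totals and risks**
Total step count: 9. Longest linear sequence: 7 (steps 1, 2, 3, 6, 7, 8, 9).

Three steps most likely to fail: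

Step 6 (the new step). The condensation may be slow under primary-amine catalysis, and the same catalyst can racemise 14 by retro-oxa-Michael, so the ee may be modest. Fallback with known chemistry, setting out from 6 and 12: a BF3·OEt2-mediated Claisen–Schmidt condensation (dioxane, rt, ester-tolerant) gives chalcone 13, now isolated. NaOAc in refluxing EtOH cyclises it to the racemic flavanone F1. Kinetic resolution by Ru-catalysed asymmetric transfer hydrogenation (RuCl(p-cymene)[(R,R)-TsDPEN], HCO2H/Et3N, about 52% conversion; catalyst antipode assigned by analogy with chromanone reductions) reduces the (2R)-enantiomer to the cis-(2R,4R)-flavan-4-ol F2 and leaves the (2S)-flavanone. The fallback rejoins the route at 14, with at most about 48% yield from F1.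

Step 7. Competing dehydrogenation to the flavone, 2,3-migration of the electron-rich B ring, or acid-induced opening at C2 could lower yield or ee. Fallback, setting out from 14: α-bromination under acidic, non-enolate conditions (CuBr2, EtOAc/CHCl3, reflux) gives the trans-3-bromoflavanone F3. Ketalisation and a silver-assisted 1,2-aryl shift of the α-bromo ketal (AgBF4, HC(OMe)3/MeOH, 50 °C) then give the same trans ester, rejoining the route at 16.

Step 3. The position being acylated is meta to both Br and OMe, and hot TiCl4 may cleave the methyl ether or acylate para to OMe. Fallback, setting out from 3: magnesium-phenoxide-directed ortho-formylation (MgCl2, Et3N, paraformaldehyde, MeCN, reflux) gives 5-bromo-2-hydroxy-3-methoxybenzaldehyde F4. MeMgBr (2.5 equiv, THF, 0 °C) gives 4-bromo-2-(1-hydroxyethyl)-6-methoxyphenol F5. Benzylic oxidation with MnO2 (CH2Cl2, rt) rejoins the route at 6.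

**Further compounds**
F1 | step 6 | rac-4-(6-bromo-8-methoxy-4-oxo-3,4-dihydro-2H-chromen-2-yl)-2,6-dimethoxyphenyl pivalate | COc1cc(C2CC(=O)c3cc(Br)cc(OC)c3O2)cc(OC)c1OC(=O)C(C)(C)C
F2 | step 6 | 4-[(2R,4R)-6-bromo-4-hydroxy-8-methoxy-3,4-dihydro-2H-chromen-2-yl]-2,6-dimethoxyphenyl pivalate | COc1cc([C@H]2C[C@@H](O)c3cc(Br)cc(OC)c3O2)cc(OC)c1OC(=O)C(C)(C)C
F3 | step 7 | 4-[(2R,3R)-3,6-dibromo-8-methoxy-4-oxo-3,4-dihydro-2H-chromen-2-yl]-2,6-dimethoxyphenyl pivalate (trans) | COc1cc([C@@H]2[C@@H](Br)C(=O)c3cc(Br)cc(OC)c3O2)cc(OC)c1OC(=O)C(C)(C)C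
F4 | step 3 | 5-bromo-2-hydroxy-3-methoxybenzaldehyde | COc1cc(Br)cc(C=O)c1O
F5 | step 3 | 4-bromo-2-(1-hydroxyethyl)-6-methoxyphenol (racemic) | COc1cc(Br)cc(C(C)O)c1O
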